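**Retrosynthetic overview**

1. Both galloylated extension units come from (−)-epicatechin 1: O-benzylation (2), C8 bromination (3) and esterification with 3,4,5-tris(benzyloxy)benzoic acid 4 give one building block, 8-bromo-hepta-O-benzyl-ECG 5, which is used twice.
2. Disconnection A (top C4–middle C6): hydride abstraction at C4 of 5 gives the cation 6 (the quinone-methide equivalent of an extension unit), which is trapped at C6 of a second molecule of 5 to give dimer 7.
3. Disconnection B (middle C4–bottom C8): the same oxidative activation of 7, trapped by the unprotected starter unit (+)-catechin 8 by way of cation 9, gives the protected trimer 10.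
4. Global hydrogenolysis of 10 gives the target 11.
5. No ring is built: rings A, B and C of each flavan unit and both galloyl rings are carried in intact from 1, 4 and 8; bonds are made top-down, A before B.

Assumption: ECG stands for (−)-epicatechin 3-O-gallate, "4β" means trans to the neighbouring 3-O-galloyl group (2,3-cis-3,4-trans), and 3,4,5-tris(benzyloxy)benzoic acid is bought.

**Route**

Step 1
Reactants: 1 (−)-epicatechin
Product: 2 5,7,3′,4′-tetra-O-benzyl-(−)-epicatechin, (2R,3R)-5,7-bis(benzyloxy)-2-[3,4-bis(benzyloxy)phenyl]chroman-3-ol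
Conditions: BnBr (4.4 equiv), K2CO3 (5 equiv), DMF, 0 °C → rt, Ar
Reagents that add atoms: benzyl bromide, BrCc1ccccc1
Why: Williamson etherification under mild carbonate conditions benzylates the four acidic phenols but not the much less acidic secondary C3 alcohol, and neither C2 nor C3 is touched (no new stereocentre).

Step 2
Reactants: 2 5,7,3′,4′-tetra-O-benzyl-(−)-epicatechin
Product: 3 8-bromo-5,7,3′,4′-tetra-O-benzyl-(−)-epicatechin, (2R,3R)-5,7-bis(benzyloxy)-8-bromo-2-[3,4-bis(benzyloxy)phenyl]chroman-3-ol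
Conditions: NBS (1.0 equiv), CH2Cl2, −78 °C → rt
Reagents that add atoms: N-bromosuccinimide, O=C1CCC(=O)N1Br
Why: Electrophilic aromatic bromination of the phloroglucinol-type ring A, which is far more electron-rich than ring B, goes selectively to C8 as is usual for 5,7-di-O-benzylflavan-3-ols because C6 is flanked by two benzyloxy groups; no stereocentre is affected.

Step 3
Reactants: 3 8-bromo-5,7,3′,4′-tetra-O-benzyl-(−)-epicatechin; 4 3,4,5-tris(benzyloxy)benzoic acid
Product: 5 8-bromo-hepta-O-benzyl-ECG, (2R,3R)-5,7-bis(benzyloxy)-8-bromo-2-[3,4-bis(benzyloxy)phenyl]chroman-3-yl 3,4,5-tris(benzyloxy)benzoate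
Conditions: 4 (1.5 equiv), DCC (1.6 equiv), DMAP (0.3 equiv), CH2Cl2, rt
Reagents that add atoms: none
Why: Steglich esterification passes the O-acylisourea of 4 through the N-acylpyridinium to the axial C3 hydroxyl without breaking the C3–O bond, so the 3R configuration is retained and the aryl bromide and benzyl ethers are inert.

Step 4
Reactants: 5 8-bromo-hepta-O-benzyl-ECG (two molecules: one is oxidised, one is the nucleophile)
Product: 7 dimer [8-bromo-hepta-O-benzyl-ECG]-(4β→6)-[8-bromo-hepta-O-benzyl-ECG], via dioxolenium ion pair 6 (not isolated)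
Conditions: DDQ (0.35 equiv), 4 Å molecular sieves, CH2Cl2, 0 °C → rt; then TMSOTf (0.2 equiv), −78 → −40 °C; Et3N quench; unreacted 5 recovered
Reagents that add atoms: none
Why: Proposed new method: DDQ abstracts the C4 hydride of about one third of 5 (the same event that underlies the known DDQ C4-alkoxylation of O-benzylated flavan-3-ols), the 3-O-galloyl carbonyl closes onto the cation from the α face to store it as the cis-fused dioxolenium 6, and TMSOTf then lets C6 of unoxidised 5 (C8 blocked by Br) attack C4 from the β face in a Friedel–Crafts-type cross-dehydrogenative coupling that sets the 3,4-trans (4β→6) bond; the closest known reactions are the Lewis-acid coupling of isolated 4-alkoxyflavans with 8-bromo nucleophiles and DDQ-mediated dehydrogenative arylation of isochromans.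

Step 5
Reactants: 7 dimer [8-bromo-hepta-O-benzyl-ECG]-(4β→6)-[8-bromo-hepta-O-benzyl-ECG]; 8 (+)-catechin
Product: 10 protected trimer (catechin unit unprotected), via dimer dioxolenium ion pair 9 (not isolated)
Conditions: DDQ (1.1 equiv), 4 Å molecular sieves, CH2Cl2, rt until DDQ is consumed; then 8 (4 equiv) in THF, BF3·OEt2 (0.3 equiv), −20 → 0 °C
Reagents that add atoms: none
Why: Proposed new method: DDQ removes the quasi-axial hydride of the only CH2 group (lower-unit C4; the upper C4–H is hindered and quasi-equatorial, close to the plane of its ring A), the lower 3-O-galloyl group again forms an α-face dioxolenium 9, and the free phloroglucinol ring of catechin attacks from the β face at its more reactive C8 (expected about 3–4:1 over C6) in a biomimetic Friedel–Crafts capture of a flavan-4-yl cation by the starter unit; the closest known reactions are the DDQ C4-alkoxylation of benzylated flavans and the acid-mediated coupling of flavan-3,4-diols or 4-thioethers with unprotected catechin.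

Step 6
Reactants: 10 protected trimer
Product: 11 CNP0112921.1
Conditions: H2 (1 atm), Pd(OH)2/C, NaOAc (2.5 equiv), THF/MeOH/H2O, rt; filtration, Sephadex LH-20
Reagents that add atoms: none
Why: Catalytic hydrogenolysis cleaves all fourteen aryl benzyl ethers and both aryl C–Br bonds in one operation while the acetate buffer takes up HBr that would otherwise cleave the acid-labile interflavan bonds; esters and all stereocentres are untouched.

**Compound list**

1 | (−)-epicatechin, 2R,3R | O[C@@H]1Cc2c(O)cc(O)cc2O[C@@H]1c1ccc(O)c(O)c1 | starting material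

2 | 5,7,3′,4′-tetra-O-benzyl-(−)-epicatechin, 2R,3R, free 3-OH | O[C@@H]1Cc2c(OCc3ccccc3)cc(OCc3ccccc3)cc2O[C@@H]1c1ccc(OCc2ccccc2)c(OCc2ccccc2)c1 | intermediate

3 | 8-bromo-5,7,3′,4′-tetra-O-benzyl-(−)-epicatechin, 2R,3R, free 3-OH | O[C@@H]1Cc2c(OCc3ccccc3)cc(OCc3ccccc3)c(Br)c2O[C@@H]1c1ccc(OCc2ccccc2)c(OCc2ccccc2)c1 | intermediate

4 | 3,4,5-tris(benzyloxy)benzoic acid | OC(=O)c1cc(OCc2ccccc2)c(OCc2ccccc2)c(OCc2ccccc2)c1 | starting material

5 | 8-bromo-hepta-O-benzyl-ECG, 2R,3R | O=C(O[C@@H]1Cc2c(OCc3ccccc3)cc(OCc3ccccc3)c(Br)c2O[C@@H]1c1ccc(OCc2ccccc2)c(OCc2ccccc2)c1)c1cc(OCc2ccccc2)c(OCc2ccccc2)c(OCc2ccccc2)c1 | intermediate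

6 | ion pair of the C4 cation of 5 (closed by the galloyl C=O onto C4 from the α face as a 3,4-cis-fused 2-aryl-1,3-dioxolan-2-ylium ring) and the 2,3-dichloro-5,6-dicyano-4-hydroxyphenolate anion | C1(c2cc(OCc3ccccc3)c(OCc3ccccc3)c(OCc3ccccc3)c2)=[O+][C@@H]2c3c(OCc4ccccc4)cc(OCc4ccccc4)c(Br)c3O[C@H](c3ccc(OCc4ccccc4)c(OCc4ccccc4)c3)[C@@H]2O1.[O-]c1c(Cl)c(Cl)c(O)c(C#N)c1C#N | intermediate

7 | dimer [8-bromo-hepta-O-benzyl-ECG]-(4β→6)-[8-bromo-hepta-O-benzyl-ECG]: upper C4 bonded to lower C6, trans to the upper 3-O-galloyl group; lower unit still C4H2; all C2 and C3 R | O=C(O[C@@H]1[C@@H](c2c(OCc3ccccc3)c(Br)c3c(c2OCc2ccccc2)C[C@@H](OC(=O)c2cc(OCc4ccccc4)c(OCc4ccccc4)c(OCc4ccccc4)c2)[C@@H](c2ccc(OCc4ccccc4)c(OCc4ccccc4)c2)O3)c2c(OCc3ccccc3)cc(OCc3ccccc3)c(Br)c2O[C@@H]1c1ccc(OCc2ccccc2)c(OCc2ccccc2)c1)c1cc(OCc2ccccc2)c(OCc2ccccc2)c(OCc2ccccc2)c1 | intermediate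

8 | (+)-catechin, 2R,3S | O[C@H]1Cc2c(O)cc(O)cc2O[C@@H]1c1ccc(O)c(O)c1 | starting material

9 | ion pair of the lower-unit C4 cation of 7 (α-face cis-fused dioxolenium formed by the lower galloyl C=O) and the 2,3-dichloro-5,6-dicyano-4-hydroxyphenolate anion | O=C(O[C@@H]1[C@@H](c2c(OCc3ccccc3)c(Br)c3c(c2OCc2ccccc2)[C@H]4[O+]=C(c2cc(OCc5ccccc5)c(OCc5ccccc5)c(OCc5ccccc5)c2)O[C@H]4[C@@H](c2ccc(OCc5ccccc5)c(OCc5ccccc5)c2)O3)c2c(OCc3ccccc3)cc(OCc3ccccc3)c(Br)c2O[C@@H]1c1ccc(OCc2ccccc2)c(OCc2ccccc2)c1)c1cc(OCc2ccccc2)c(OCc2ccccc2)c(OCc2ccccc2)c1.[O-]c1c(Cl)c(Cl)c(O)c(C#N)c1C#N | intermediate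

10 | protected trimer; fourteen benzyl ethers, two C8 bromines, catechin unit free; both interflavan bonds trans to the adjacent 3-O-galloyl group | O=C(O[C@@H]1[C@@H](c2c(OCc3ccccc3)c(Br)c3c(c2OCc2ccccc2)[C@H](c2c(O)cc(O)c4c2O[C@H](c2ccc(O)c(O)c2)[C@@H](O)C4)[C@@H](OC(=O)c2cc(OCc4ccccc4)c(OCc4ccccc4)c(OCc4ccccc4)c2)[C@@H](c2ccc(OCc4ccccc4)c(OCc4ccccc4)c2)O3)c2c(OCc3ccccc3)cc(OCc3ccccc3)c(Br)c2O[C@@H]1c1ccc(OCc2ccccc2)c(OCc2ccccc2)c1)c1cc(OCc2ccccc2)c(OCc2ccccc2)c(OCc2ccccc2)c1 | intermediate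

11 | CNP0112921.1; top and middle units 2R,3R with 4β bonds, bottom unit 2R,3S | O=C(O[C@@H]1[C@@H](c2c(O)cc3c(c2O)[C@H](c2c(O)cc(O)c4c2O[C@H](c2ccc(O)c(O)c2)[C@@H](O)C4)[C@@H](OC(=O)c2cc(O)c(O)c(O)c2)[C@@H](c2ccc(O)c(O)c2)O3)c2c(O)cc(O)cc2O[C@@H]1c1ccc(O)c(O)c1)c1cc(O)c(O)c(O)c1 | target

**Count and risks**

Total steps: 6. Longest linear sequence: 6 (1 → 2 → 3 → 5 → 7 → 10 → 11); acid 4 enters at step 3 and catechin 8 at step 5.

The three steps most likely to fail:

Step 4 (oxidative self-coupling). Risks are that the stored cation does not re-ionise cleanly, over-oxidises, or that the hindered, bromine-deactivated C6 reacts too slowly. The fallback sets out from 5 and comes back at 7. It replaces the dehydrogenative coupling by stepwise activation through an isolated C4 ether: 5 is oxidised with DDQ (1.2 equiv) in the presence of 2-ethoxyethanol (CH2Cl2, rt) to 8-bromo-4β-(2-ethoxyethoxy)-hepta-O-benzyl-ECG F1. F1 is then condensed with excess 5 (3 equiv) under TMSOTf in CH2Cl2 at −78 °C to give 7.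

Step 5 (hydride abstraction from the dimer and capture by unprotected catechin). Risks are unselective or failed oxidation of 7, and C6 attack on catechin. The fallback sets out from 5 and comes back at 10, bypassing 7. It uses orthogonal activation, with the leaving group placed on the middle unit before dimerisation. The ethoxyethyl ether of 5 described above, 8-bromo-4β-(2-ethoxyethoxy)-hepta-O-benzyl-ECG F1, is treated with benzyl mercaptan and BF3·OEt2 (CH2Cl2, −20 °C) to give 8-bromo-4β-benzylsulfanyl-hepta-O-benzyl-ECG F2. A second portion of F1 is ionised with TMSOTf at −78 °C (the thioether is inert to this hard activator) and adds at C6 of excess F2 to give the dimeric 4β-benzylsulfanyl compound [8-bromo-hepta-O-benzyl-ECG]-(4β→6)-[8-bromo-4β-benzylsulfanyl-hepta-O-benzyl-ECG] F3. Thiophilic activation of F3 with AgBF4 in THF at 0 °C in the presence of 8 (4 equiv) then gives 10.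

Step 1 (fourfold benzylation). Risks are C-benzylation of ring A at C6 and C8 and base-induced epimerisation at C2. The fallback sets out from 1 and comes back at 2. Epicatechin is peracetylated (Ac2O, pyridine, rt) to (−)-epicatechin pentaacetate F4. F4 is then subjected to one-pot deacetylation–benzylation (BnCl, NaH, H2O added slowly, DMF, 0 °C → rt). Each aryl acetate is cleaved and the phenoxide benzylated as it is released, which keeps the phenoxide concentration low and suppresses C-alkylation. The slower-reacting secondary acetate stays on, giving 3-O-acetyl-5,7,3′,4′-tetra-O-benzyl-(−)-epicatechin F5. Methanolysis of F5 (K2CO3, MeOH/THF, rt) gives 2.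

**Further compounds**

F1 | step 4 | 8-bromo-4β-(2-ethoxyethoxy)-hepta-O-benzyl-ECG (ether trans to the 3-O-galloyl group) | O=C(O[C@@H]1[C@@H](OCCOCC)c2c(OCc3ccccc3)cc(OCc3ccccc3)c(Br)c2O[C@@H]1c1ccc(OCc2ccccc2)c(OCc2ccccc2)c1)c1cc(OCc2ccccc2)c(OCc2ccccc2)c(OCc2ccccc2)c1

F2 | step 5 | 8-bromo-4β-benzylsulfanyl-hepta-O-benzyl-ECG | O=C(O[C@@H]1[C@@H](SCc3ccccc3)c2c(OCc3ccccc3)cc(OCc3ccccc3)c(Br)c2O[C@@H]1c1ccc(OCc2ccccc2)c(OCc2ccccc2)c1)c1cc(OCc2ccccc2)c(OCc2ccccc2)c(OCc2ccccc2)c1

F3 | step 5 | dimer [8-bromo-hepta-O-benzyl-ECG]-(4β→6)-[8-bromo-4β-benzylsulfanyl-hepta-O-benzyl-ECG] | O=C(O[C@@H]1[C@@H](c2c(OCc3ccccc3)c(Br)c3c(c2OCc2ccccc2)[C@H](SCc2ccccc2)[C@@H](OC(=O)c2cc(OCc4ccccc4)c(OCc4ccccc4)c(OCc4ccccc4)c2)[C@@H](c2ccc(OCc4ccccc4)c(OCc4ccccc4)c2)O3)c2c(OCc3ccccc3)cc(OCc3ccccc3)c(Br)c2O[C@@H]1c1ccc(OCc2ccccc2)c(OCc2ccccc2)c1)c1cc(OCc2ccccc2)c(OCc2ccccc2)c(OCc2ccccc2)c1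

F4 | step 1 | (−)-epicatechin pentaacetate, 2R,3R | CC(=O)O[C@@H]1Cc2c(OC(C)=O)cc(OC(C)=O)cc2O[C@@H]1c1ccc(OC(C)=O)c(OC(C)=O)c1

F5 | step 1 | 3-O-acetyl-5,7,3′,4′-tetra-O-benzyl-(−)-epicatechin, 2R,3R | CC(=O)O[C@@H]1Cc2c(OCc3ccccc3)cc(OCc3ccccc3)cc2O[C@@H]1c1ccc(OCc2ccccc2)c(OCc2ccccc2)c1
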